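## Retrosynthetic overview

1. The target comes from its tetrabenzyl ether (three O-benzyl groups on C6–C8, one on the phenol) by a final hydrogenolysis.
2. Key disconnection O1–C2: the γ-pyrone is closed last, by C–O bond formation, in an oxidative 6-endo-dig cyclisation of a 2-(1-hydroxyalk-2-ynyl) ketone.
3. C4–C4a: aldol addition of the carbocyclic β-hydroxy ketone to a 5-arylpent-2-ynal.
4. C4a–C5: the carbocycle is formed first, by Ferrier carbocyclisation of a D-gluco hex-5-enopyranoside. C6, C7 and C8 are C2, C3 and C4 of D-glucose, and C5 is set in this ring closure.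
5. The ynal comes from O-benzyl isovanillyl chloride by propargylation and formylation.

Assumption: 3-(benzyloxy)-4-methoxybenzyl chloride is taken as a cheap catalogue compound; atom labels O1, C2 to C8a follow chromone numbering.

## Route

Step 1
Reactants: 1 methyl α-D-glucopyranoside
Product: 2 methyl 6-deoxy-6-iodo-α-D-glucopyranoside
Conditions: I2, PPh3, imidazole, THF, 65 °C
Reagents that add atoms: iodine, II
Why: Garegg–Samuelsson (Appel-type) iodination, in which the alkoxyphosphonium ion forms only at the unhindered primary hydroxyl and is displaced by iodide, so no stereocenter is touched.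

Step 2
Reactants: 2 methyl 6-deoxy-6-iodo-α-D-glucopyranoside
Product: 4 methyl 2,3,4-tri-O-benzyl-6-deoxy-α-D-xylo-hex-5-enopyranoside, via tribenzyl 6-iodide 3 (not isolated)
Conditions: NaH (6 equiv), BnBr (3.5 equiv), DMF, 0 °C to rt
Reagents that add atoms: benzyl bromide, BrCc1ccccc1
Why: Williamson ether synthesis on the three secondary hydroxyls and, with the excess NaH, E2 dehydroiodination across C5–C6 give the exocyclic enol ether in one flask, C1–C4 keeping the α-D-gluco configuration.

Step 3
Reactants: 4 methyl 2,3,4-tri-O-benzyl-6-deoxy-α-D-xylo-hex-5-enopyranoside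
Product: 6 (2S,3R,4S,5S)-2,3,4-tris(benzyloxy)-5-hydroxycyclohexan-1-one, via acyclic mercurio keto aldehyde 5 (not isolated)
Conditions: Hg(OCOCF3)2 (3 mol %), acetone–H2O (3:2), rt
Reagents that add atoms: water, O
Why: Ferrier carbocyclization, in which oxymercuration of the enol ether and loss of methanol give keto aldehyde 5, whose mercury enolate closes by intramolecular aldol addition through a chair transition state that places the new hydroxyl axial and cis to the neighbouring benzyloxy group (5S, about 9:1), while C2, C3 and C4 of D-glucose become the other three stereocenters unchanged.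

Step 4
Reactants: 7 3-(benzyloxy)-4-methoxybenzyl chloride; 8 propargyl bromide
Product: 10 4-[3-(benzyloxy)-4-methoxyphenyl]but-1-yne, via allenylmagnesium bromide 9 (not isolated)
Conditions: 8, Mg, HgCl2 (1 mol %), Et2O, 0 °C; then 7, THF, 0 °C to rt
Reagents that add atoms: none
Why: Grignard formation from 8 gives allenylmagnesium bromide, which alkylates the electron-rich benzylic chloride through its γ-carbon (SE2′ coupling) to give the terminal homopropargyl arene; no stereocenter is involved.

Step 5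
Reactants: 10 4-[3-(benzyloxy)-4-methoxyphenyl]but-1-yne
Product: 13 5-[3-(benzyloxy)-4-methoxyphenyl]pent-2-ynal, via lithium acetylide 11 (not isolated), via lithium aminoalkoxide 12 (not isolated)
Conditions: n-BuLi, THF, −78 °C; DMF, −78 to 0 °C; inverse quench into cold aq. AcOH/MTBE
Reagents that add atoms: N,N-dimethylformamide, CN(C)C=O
Why: Formylation of the lithium acetylide with DMF, in which the tetrahedral aminoalkoxide survives until the acidic inverse quench, which also protonates dimethylamine and so keeps it from adding to the ynal.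

Step 6
Reactants: 6 (2S,3R,4S,5S)-2,3,4-tris(benzyloxy)-5-hydroxycyclohexan-1-one; 13 5-[3-(benzyloxy)-4-methoxyphenyl]pent-2-ynal
Product: 15 (2S,3R,4S,5S)-2,3,4-tris(benzyloxy)-6-{5-[3-(benzyloxy)-4-methoxyphenyl]-1-hydroxypent-2-yn-1-yl}-5-hydroxycyclohexan-1-one, via dilithium enolate alkoxide 14 (not isolated)
Conditions: LiN(i-Pr)2 (2.2 equiv), THF, −78 °C; 13, −78 °C; AcOH, −78 °C
Reagents that add atoms: none
Why: Directed aldol addition, in which kinetic deprotonation of the β-oxido ketone at its CH2 gives a dianion that cannot undergo β-elimination and 1,2-addition to the ynal forms the C4–C4a bond; the two new stereocenters form as a mixture and are both erased in step 7, while C2–C5 of the ring are untouched.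

Step 7
Reactants: 15 (2S,3R,4S,5S)-2,3,4-tris(benzyloxy)-6-{5-[3-(benzyloxy)-4-methoxyphenyl]-1-hydroxypent-2-yn-1-yl}-5-hydroxycyclohexan-1-one
Product: 17 (5S,6S,7R,8S)-6,7,8-tris(benzyloxy)-2-{2-[3-(benzyloxy)-4-methoxyphenyl]ethyl}-5-hydroxy-5,6,7,8-tetrahydro-4H-chromen-4-one, via alkynyl diketone 16 (not isolated)
Conditions: MnO2 (15 equiv), Et3N (0.3 equiv), CH2Cl2, rt
Reagents that add atoms: none
Why: Proposed new method: a one-flask oxidative cycloisomerisation on the unprotected diol, in which MnO2 dehydrogenates only the propargylic carbinol (the C5 carbinol is unactivated in 15 and, once the enol or pyrone exists, its C–H lies pseudo-equatorial, in the plane of the π-system and hydrogen-bonded to the C4 carbonyl, the slow case for MnO2) and the triethylammonium enolate of alkynyl 1,3-diketone 16 closes 6-endo-dig through its enol oxygen onto the ynone β-carbon (oxa-Michael addition forming O1–C2) faster than the neutral C5 hydroxyl can add or be eliminated; the closest known reaction types are MnO2 tandem oxidation–trapping of propargylic alcohols and the base- or acid-mediated 6-endo-dig cyclisation of isolated alkynyl 1,3-diketones to γ-pyrones, which have not been combined on a free β-hydroxy aldol of this kind; no stereocenter is formed and C5–C8 are untouched.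

Step 8
Reactants: 17 (5S,6S,7R,8S)-6,7,8-tris(benzyloxy)-2-{2-[3-(benzyloxy)-4-methoxyphenyl]ethyl}-5-hydroxy-5,6,7,8-tetrahydro-4H-chromen-4-one
Product: 18 (5S,6S,7R,8S)-5,6,7,8-tetrahydroxy-2-[2-(3-hydroxy-4-methoxyphenyl)ethyl]-5,6,7,8-tetrahydro-4H-chromen-4-one
Conditions: H2 (1 atm), Pd(OH)2/C, EtOAc–MeOH, rt
Reagents that add atoms: none
Why: Hydrogenolysis of the four benzyl ethers (three alkyl, one aryl) under neutral conditions leaves the γ-pyrone and the four carbinol centers untouched, so the (5S,6S,7R,8S) configuration is carried into the target.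

## Compound list

1 | methyl α-D-glucopyranoside | OC[C@H]1O[C@H](OC)[C@H](O)[C@@H](O)[C@@H]1O | starting material
2 | methyl 6-deoxy-6-iodo-α-D-glucopyranoside | IC[C@H]1O[C@H](OC)[C@H](O)[C@@H](O)[C@@H]1O | intermediate
3 | methyl 2,3,4-tri-O-benzyl-6-deoxy-6-iodo-α-D-glucopyranoside | IC[C@H]1O[C@H](OC)[C@H](OCc2ccccc2)[C@@H](OCc2ccccc2)[C@@H]1OCc1ccccc1 | intermediate (not isolated)
4 | methyl 2,3,4-tri-O-benzyl-6-deoxy-α-D-xylo-hex-5-enopyranoside | C=C1O[C@H](OC)[C@H](OCc2ccccc2)[C@@H](OCc2ccccc2)[C@@H]1OCc1ccccc1 | intermediate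
5 | 2,3,4-tri-O-benzyl-6-deoxy-6-[(trifluoroacetoxy)mercurio]-D-xylo-hexos-5-ulose, open-chain keto aldehyde | O=C[C@H](OCc1ccccc1)[C@@H](OCc1ccccc1)[C@H](OCc1ccccc1)C(=O)C[Hg]OC(=O)C(F)(F)F | intermediate (not isolated)
6 | (2S,3R,4S,5S)-2,3,4-tris(benzyloxy)-5-hydroxycyclohexan-1-one | O=C1[C@@H](OCc2ccccc2)[C@H](OCc2ccccc2)[C@@H](OCc2ccccc2)[C@@H](O)C1 | intermediate
7 | 3-(benzyloxy)-4-methoxybenzyl chloride | COc1ccc(CCl)cc1OCc1ccccc1 | starting material
8 | propargyl bromide (3-bromoprop-1-yne) | C#CCBr | starting material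
9 | allenylmagnesium bromide | C=C=C[Mg]Br | intermediate (not isolated)
10 | 4-[3-(benzyloxy)-4-methoxyphenyl]but-1-yne | COc1ccc(CCC#C)cc1OCc1ccccc1 | intermediate
11 | lithium acetylide of 10 | COc1ccc(CCC#C[Li])cc1OCc1ccccc1 | intermediate (not isolated)
12 | lithium 5-[3-(benzyloxy)-4-methoxyphenyl]-1-(dimethylamino)pent-2-yn-1-olate | COc1ccc(CCC#CC(O[Li])N(C)C)cc1OCc1ccccc1 | intermediate (not isolated)
13 | 5-[3-(benzyloxy)-4-methoxyphenyl]pent-2-ynal | COc1ccc(CCC#CC=O)cc1OCc1ccccc1 | intermediate
14 | dilithium enolate alkoxide of 6 (C1–C6 enolate, C5 alkoxide) | [Li]OC1=C[C@H](O[Li])[C@H](OCc2ccccc2)[C@@H](OCc2ccccc2)[C@@H]1OCc1ccccc1 | intermediate (not isolated)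
15 | (2S,3R,4S,5S)-2,3,4-tris(benzyloxy)-6-{5-[3-(benzyloxy)-4-methoxyphenyl]-1-hydroxypent-2-yn-1-yl}-5-hydroxycyclohexan-1-one, mixture of epimers at C6 and at the carbinol carbon | O=C1C(C(O)C#CCCc2ccc(OC)c(OCc3ccccc3)c2)[C@H](O)[C@H](OCc2ccccc2)[C@@H](OCc2ccccc2)[C@@H]1OCc1ccccc1 | intermediate
16 | (2S,3R,4S,5S)-2,3,4-tris(benzyloxy)-6-{5-[3-(benzyloxy)-4-methoxyphenyl]pent-2-ynoyl}-5-hydroxycyclohexan-1-one, enolised alkynyl 1,3-diketone | O=C1C(C(=O)C#CCCc2ccc(OC)c(OCc3ccccc3)c2)[C@H](O)[C@H](OCc2ccccc2)[C@@H](OCc2ccccc2)[C@@H]1OCc1ccccc1 | intermediate (not isolated)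
17 | (5S,6S,7R,8S)-6,7,8-tris(benzyloxy)-2-{2-[3-(benzyloxy)-4-methoxyphenyl]ethyl}-5-hydroxy-5,6,7,8-tetrahydro-4H-chromen-4-one | COc1ccc(CCc2cc(=O)c3c(o2)[C@@H](OCc4ccccc4)[C@H](OCc4ccccc4)[C@@H](OCc4ccccc4)[C@H]3O)cc1OCc1ccccc1 | intermediate
18 | (5S,6S,7R,8S)-5,6,7,8-tetrahydroxy-2-[2-(3-hydroxy-4-methoxyphenyl)ethyl]-5,6,7,8-tetrahydro-4H-chromen-4-one (CNP0224308.1) | COc1ccc(CCc2cc(=O)c3c(o2)[C@@H](O)[C@H](O)[C@@H](O)[C@H]3O)cc1O | target

## Step count and risks

Total step count: 8. Longest linear sequence: 6 (steps 1, 2, 3, 6, 7, 8); the ynal branch (steps 4 and 5) joins at step 6.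

The three steps most likely to fail:

Step 7, the proposed new step. The risks are over-oxidation of the C5 carbinol once it has become allylic, and addition of the C5 hydroxyl instead of the enol oxygen to the ynone. The fallback uses known chemistry only and sets out from 6. TESOTf and 2,6-lutidine (CH2Cl2, −78 °C) give the 5-O-triethylsilyl ether of 6, F1. LiN(i-Pr)2 (1.1 equiv, THF, −78 °C) and 13 give the 5-O-triethylsilyl ether of 15, F2. Dess–Martin periodinane oxidises the propargylic carbinol to the 5-O-triethylsilyl ether of 16, F3. TsOH in CH2Cl2–MeOH then closes the pyrone 6-endo-dig and removes the silyl group, and the fallback comes back to the route at 17.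

Step 6. The risks are deprotonation at C2 instead of C6 and retro-aldol opening of the dianion. The fallback sets out from 6. TMSCl with LiN(i-Pr)2 as internal quench (THF, −78 °C) gives the 1,5-bis-O-trimethylsilyl derivative of 6, F4 (C5 silyl ether and C1–C6 silyl enol ether). A Mukaiyama aldol addition to 13 (BF3·OEt2, CH2Cl2, −78 °C) followed by citric acid in MeOH removes both silyl groups, and the fallback comes back to the route at 15.

Step 8. The risks are hydrogenolysis of the pyronylic C8–O or C5–O bonds and reduction of the C2–C3 double bond. The fallback is Lewis-acid debenzylation with BCl3 and pentamethylbenzene as benzyl-cation scavenger (CH2Cl2, −78 °C, MeOH quench); it sets out from 17, comes back at 18 and makes no new compound (F0).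

## Further compounds

F1 | step 7 | 5-O-triethylsilyl ether of 6 | O=C1[C@@H](OCc2ccccc2)[C@H](OCc2ccccc2)[C@@H](OCc2ccccc2)[C@@H](O[Si](CC)(CC)CC)C1
F2 | step 7 | 5-O-triethylsilyl ether of 15 | O=C1C(C(O)C#CCCc2ccc(OC)c(OCc3ccccc3)c2)[C@H](O[Si](CC)(CC)CC)[C@H](OCc2ccccc2)[C@@H](OCc2ccccc2)[C@@H]1OCc1ccccc1
F3 | step 7 | 5-O-triethylsilyl ether of 16 | O=C1C(C(=O)C#CCCc2ccc(OC)c(OCc3ccccc3)c2)[C@H](O[Si](CC)(CC)CC)[C@H](OCc2ccccc2)[C@@H](OCc2ccccc2)[C@@H]1OCc1ccccc1
F4 | step 6 | 1,5-bis-O-trimethylsilyl derivative of 6 (C1–C6 silyl enol ether, C5 silyl ether) | C[Si](C)(C)OC1=C[C@H](O[Si](C)(C)C)[C@H](OCc2ccccc2)[C@@H](OCc2ccccc2)[C@@H]1OCc1ccccc1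
F0 | step 8 | none | none
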